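**Numbering used throughout**

1 4-fluoro-2,6-dimethoxybenzaldehyde; 2 4-fluoro-2-hydroxy-6-methoxybenzaldehyde; 3 ring D–E fluoride; 4 bromide of 1; 5 pinacol boronate; 6 4-fluoro-3-hydroxy-2,6-dimethoxybenzaldehyde; 7 ring C–D–E fluoride; 8 2,6-dimethoxybenzene-1,4-diol; 9 4-fluoro-3,5-dimethoxybenzaldehyde; 10 ring A–B phenol; 11 pentameric tetra-aldehyde; 12 its tetrakis(formate); 13 nonamethyl ether tetraphenol; 14 target. Full names and SMILES are in the compound list.

## Analysis of the target

Compound 14 is a linear chain of five benzene rings held together by four diaryl ether oxygens and carrying thirteen free phenolic hydroxyls; it has no stereocentre. Lettered from the 2,4,6-trihydroxyphenoxy end, ring A is a phloroglucinol unit bound through the carbon between two hydroxyls. Ring B is 1,4-dioxygenated, with two hydroxyls flanking the oxygen that leads to ring C. Ring C has a single CH, two neighbouring ether oxygens (to B and to D) and then three adjacent hydroxyls; ring D has an ether oxygen at each end of a 1,3,4,5-tetraoxygenated pattern; ring E is a 3,4,5-trihydroxyphenoxy group. The pyrogallol and hydroquinone-type arrays oxidise easily in air, above all as phenoxides, so the hydroxyls are best carried as methyl ethers and freed last under acid. The difficulty lies in making four C–O bonds between electron-rich, ortho-substituted rings (the B–C ether has three ortho oxygens) and in placing thirteen oxygens without regiochemical doubt. The strategy rests on one regularity: the ring A hydroxyl opposite the ether carbon, and the central hydroxyl of the three adjacent oxygens on each of rings C, D and E, all lie para to a ring carbon that bears a diaryl ether oxygen. A formyl group at each of these four carbons would activate fluoride displacement at exactly that ether carbon and could afterwards be exchanged for the hydroxyl; ring B has no such position and needs none, since both of its ether oxygens can serve as nucleophiles.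

## Retrosynthetic reasoning

14 from 13. The last operation is cleavage of nine O–CH3 bonds. Methyl ethers are chosen because they survive carbonate bases at 100 °C, palladium catalysis and peracid, and because they can be removed under acidic, non-oxidising conditions that suit a polyphenol.

13 from 11 (through 12). The four aryl C–OH bonds para to the ether carbons of rings A, C, D and E are traced back to four aryl C–CHO bonds. Cutting here means that the group which made each ether bond possible becomes the oxygen that the target needs at the same carbon. The forward reaction must insert oxygen between ring and formyl carbon at all four sites with aryl, not hydride, migration, and must leave the five electron-rich rings untouched.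

11 from 10 and 7. The B–O–C ether is cut between the oxygen and the ring C carbon, because ring C carries a formyl group para to that carbon and ring B has no activating position. This splits the chain into a two-ring phenol and a three-ring fluoride. It is the most crowded of the four ethers, so it is the one whose partners are each prepared separately and joined last.

7 from 6 and 3. The C–O–D ether is cut on the ring D side, where the formyl group of ring D is para. Ring C enters as 6, a phenol that already carries its own fluoride. This is possible because a phenoxide next to a fluoride switches that fluoride off until the oxygen has been arylated.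

3 from 2 and 1. The D–O–E ether is cut on the ring E side. Ring D enters as the salicylaldehyde-type phenol 2, again with a dormant fluoride, and ring E as 1.

10 from 8 and 9. The A–O–B ether is cut on the ring A side. The hydroquinone 8 needs no protecting group: the fluorine-bearing carbon of 9 sits between two methoxy groups, and only the hydroxyl of 8 that has hydrogen neighbours can reach it.

6 and 2 from 1. Both hydroxy-fluoro-aldehydes derive from the same purchasable aldehyde. Compound 2 arises by removing one of the two methyl groups ortho to the formyl group. Compound 6 arises by putting oxygen on one of the two equivalent ring CH positions, through bromide 4 and boronate 5.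

## Alternatives that were turned down

Alternative 1: Ring C is assembled last from a four-carbon and a two-carbon partner. The four-carbon partner is the cyclobutenone 2-[3,4-dimethoxy-5-(3,4,5-trimethoxyphenoxy)phenoxy]-3,4-dimethoxycyclobut-2-en-1-one A2, which carries rings D and E. The two-carbon partner is the ethynyl ether of the ring A–B phenol, 2-(ethynyloxy)-1,3-dimethoxy-5-(2,4,6-trimethoxyphenoxy)benzene A3. On heating, A2 would open to a vinylketene, which adds across the alkyne of A3 in a (2+2) sense. The new cyclobutenone opens again, and a 6π closure with enolisation gives ring C as the phenol A1, the dodecamethyl ether of 14 with one ring C hydroxyl free.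
- For it: three C–C bonds of the most crowded ring form in one operation, with regiochemistry fixed by the polarity of the ynol ether. Both ether oxygens of ring C are already on the partners, so the tri-ortho-substituted substitution of step 8 is avoided. On that point it is the stronger plan.
- Against it: A3 is an aryl ynol ether of a 2,6-dimethoxyphenol, a class that is laborious to prepare and prone to hydration and polymerisation. A2 requires an unsymmetrical, partly reduced squarate with a bulky aryloxy group. Each partner still contains a diaryl ether (A–B in A3, D–E in A2), so a second ether-forming method is needed in any case. A1 carries twelve methyl ethers instead of nine.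
- Comparison: the chosen route makes all four ethers by one reaction type from three purchasable arenes, obtains each of the four hydroxyls from the group that enabled the coupling, and is far shorter.

Alternative 2: Ring A is built last by cutting the two C–C bonds between its CH carbons and the hydroxyl-bearing carbons next to the ether carbon. The ring B–C–D–E phenol would first be converted into the aryloxymalonate dimethyl 2-{3,5-dimethoxy-4-[3,4,5-trimethoxy-2-(3,4-dimethoxy-5-(3,4,5-trimethoxyphenoxy)phenoxy)phenoxy]phenoxy}propanedioate A5. The doubly deprotonated dimethyl 3-oxopentanedioate A6 is then acylated by both ester groups of A5 under a methoxide base, which closes ring A as the phloroglucinol diester A4.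
- For it: the 1,3,5-trihydroxy pattern is produced directly with its oxygens in place, and no substitution at a carbon flanked by two methoxy groups is needed. On regiocontrol of ring A it is equal to the chosen route.
- Against it: A5 presupposes the whole B–C–D–E chain, that is, the three harder ethers. A substituted malonate has an acidic CH, is deprotonated by the base and is then a poor acyl donor, so a double Claisen condensation is much less dependable here than with an unsubstituted malonate. A4 still needs ester hydrolysis and two decarboxylations.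
- Comparison: the A–B ether is the easiest of the four in the chosen route (an unhindered phenoxide and a sterically self-limiting reaction), so this plan spends its key step where no problem exists and adds steps.

Alternative 3: The C–O–D and D–O–E ethers are traced back to ester linkages in the depside 2,3,4-trimethoxy-6-[2,6-dimethoxy-4-(2,4,6-trimethoxyphenoxy)phenoxy]phenyl 3,4-dimethoxy-5-[(3,4,5-trimethoxybenzoyl)oxy]benzoate A8. A zerovalent nickel catalyst with a chelating dialkylphosphine would insert into each acyl C–O bond, lose CO and reductively eliminate the diaryl ether, giving the tridecamethyl ether A7.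
- For it: A8 comes from two simple acylations with gallic acid derivatives, which even a hindered phenol accepts. No peracid meets the electron-rich rings and A7 has no free phenol. On both points it is stronger than the chosen route.
- Against it: decarbonylative etherification is dependable mainly for electron-poor aroyl esters. Here both acyl groups are electron-rich trialkoxybenzoyl units, for which C–O reductive elimination from nickel is slow, and the ring C phenoxide partner has two ortho substituents. Both esters must react in the same molecule, and any ester that is merely cleaved ends the chain. The A–B and B–C ethers are not addressed, and thirteen methyl ethers must be removed.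
- Comparison: the chosen route relies on addition–elimination at fluoro-aldehydes and a stoichiometric oxidation, both predictable site by site, and reaches a less heavily methylated precursor.

Key step: step 9

Remark on the chemistry: none of the diaryl ether axes is expected to be configurationally stable at room temperature, so 14 and all intermediates are treated as single achiral compounds; 1, 8 and 9 are taken as purchasable.

## Route

Step 1
Reactants: 1 4-fluoro-2,6-dimethoxybenzaldehyde
Product: 2 4-fluoro-2-hydroxy-6-methoxybenzaldehyde
Conditions: BCl3 (1.1 equiv), CH2Cl2, −78 → 0 °C; aqueous work-up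
Reagents that add atoms: none
Why: Chelation-directed ether cleavage: BCl3 binds the carbonyl oxygen and one ortho methoxy oxygen in a six-membered chelate and chloride removes that methyl group; the resulting aryloxyboron chelate ties up the carbonyl, so the second methoxy group and the C–F bond should stay intact.

Step 2
Reactants: 2 4-fluoro-2-hydroxy-6-methoxybenzaldehyde; 1 4-fluoro-2,6-dimethoxybenzaldehyde (4 equiv, excess recovered)
Product: 3 4-fluoro-2-(4-formyl-3,5-dimethoxyphenoxy)-6-methoxybenzaldehyde
Conditions: Cs2CO3, DMSO, 100 °C, Ar; 2 added slowly to 1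
Reagents that add atoms: none
Why: Nucleophilic aromatic substitution (addition–elimination): the phenoxide of 2 attacks the fluorine-bearing carbon of 1 para to the formyl group; 2 cannot condense with itself because its fluoride is switched off while its ring is a phenoxide, and the excess of 1 keeps the newly activated fluoride of 3 from reacting further.

Step 3
Reactants: 1 4-fluoro-2,6-dimethoxybenzaldehyde
Product: 4 3-bromo-4-fluoro-2,6-dimethoxybenzaldehyde
Conditions: NBS (1.05 equiv), MeCN, 0 °C → rt, dark
Reagents that add atoms: N-bromosuccinimide (NBS), BrN1C(=O)CCC1=O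
Why: Electrophilic aromatic bromination; the two ring CH positions of 1 are equivalent and each lies ortho to one methoxy group and para to the other, so one equivalent should give a single monobromide.

Step 4
Reactants: 4 3-bromo-4-fluoro-2,6-dimethoxybenzaldehyde
Product: 5 4-fluoro-2,6-dimethoxy-3-(4,4,5,5-tetramethyl-1,3,2-dioxaborolan-2-yl)benzaldehyde
Conditions: B2pin2, Pd(OAc)2 (5 mol %), SPhos (10 mol %), KOAc, 1,4-dioxane, 90 °C
Reagents that add atoms: bis(pinacolato)diboron (B2pin2), CC1(C)OB(OC1(C)C)B1OC(C)(C)C(C)(C)O1
Why: Miyaura borylation; the electron-rich biarylphosphine SPhos on zerovalent palladium (formed in situ from Pd(OAc)2) is chosen because the C–Br bond is flanked by fluorine and methoxy, and KOAc is too weak a base to touch the aldehyde or the aryl fluoride.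

Step 5
Reactants: 5 4-fluoro-2,6-dimethoxy-3-(4,4,5,5-tetramethyl-1,3,2-dioxaborolan-2-yl)benzaldehyde
Product: 6 4-fluoro-3-hydroxy-2,6-dimethoxybenzaldehyde
Conditions: NaBO3·4H2O, THF/H2O (1:1), rt
Reagents that add atoms: sodium perborate tetrahydrate (NaBO3·4H2O), [Na+].[Na+].O[B-]1(O)OO[B-](O)(O)OO1
Why: Oxidation of an arylboronate by a nucleophilic peroxide (aryl shift from boron to oxygen, then B–O hydrolysis); perborate is mild, and the aldehyde, which has no ortho or para hydroxyl and is therefore not prone to Dakin oxidation, should survive together with the fluoride.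

Step 6
Reactants: 6 4-fluoro-3-hydroxy-2,6-dimethoxybenzaldehyde; 3 4-fluoro-2-(4-formyl-3,5-dimethoxyphenoxy)-6-methoxybenzaldehyde (1.1 equiv)
Product: 7 4-fluoro-3-[4-formyl-3-(4-formyl-3,5-dimethoxyphenoxy)-5-methoxyphenoxy]-2,6-dimethoxybenzaldehyde
Conditions: K2CO3, DMF, 70 °C, Ar
Reagents that add atoms: none
Why: Nucleophilic aromatic substitution: the phenoxide of 6 displaces the unhindered ring D fluoride of 3 para to formyl; 6 does not self-condense because the ortho phenoxide deactivates its own fluoride, and the fluoride of 7, active once the oxygen is arylated, is shielded by the new ortho aryloxy group and meets no phenoxide once 6 is consumed.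

Step 7
Reactants: 8 2,6-dimethoxybenzene-1,4-diol (1.2 equiv); 9 4-fluoro-3,5-dimethoxybenzaldehyde
Product: 10 4-(4-hydroxy-3,5-dimethoxyphenoxy)-3,5-dimethoxybenzaldehyde
Conditions: K2CO3, degassed DMF, Ar, 100 °C
Reagents that add atoms: none
Why: Nucleophilic aromatic substitution: only the hydroxyl of 8 with hydrogen neighbours (probably also the more acidic one) can reach the fluorine-bearing carbon of 9, which sits between two methoxy groups; attack by the other oxygen or a second arylation would require a diaryl ether with four ortho substituents, so the reaction should stop at 10, and air is excluded because the hydroquinone anion oxidises easily.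

Step 8
Reactants: 10 4-(4-hydroxy-3,5-dimethoxyphenoxy)-3,5-dimethoxybenzaldehyde (1.3 equiv); 7 4-fluoro-3-[4-formyl-3-(4-formyl-3,5-dimethoxyphenoxy)-5-methoxyphenoxy]-2,6-dimethoxybenzaldehyde
Product: 11 4-[4-(4-formyl-2,6-dimethoxyphenoxy)-2,6-dimethoxyphenoxy]-3-[4-formyl-3-(4-formyl-3,5-dimethoxyphenoxy)-5-methoxyphenoxy]-2,6-dimethoxybenzaldehyde
Conditions: Cs2CO3, degassed DMSO, Ar, 100 °C
Reagents that add atoms: none
Why: Nucleophilic aromatic substitution joining the two halves: the 2,6-dimethoxyphenoxide of 10 attacks the ring C fluoride of 7 para to formyl; Cs2CO3 in DMSO gives a loosely paired phenoxide for this crowded ether, and fluoride should be displaced far faster than the aryloxy groups para or ortho to the other formyl groups, because the rate-limiting addition is favoured at the carbon that bears fluorine.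

Step 9
Reactants: 11 4-[4-(4-formyl-2,6-dimethoxyphenoxy)-2,6-dimethoxyphenoxy]-3-[4-formyl-3-(4-formyl-3,5-dimethoxyphenoxy)-5-methoxyphenoxy]-2,6-dimethoxybenzaldehyde
Product: 13 4-[4-(4-hydroxy-2,6-dimethoxyphenoxy)-2,6-dimethoxyphenoxy]-3-[4-hydroxy-3-(4-hydroxy-3,5-dimethoxyphenoxy)-5-methoxyphenoxy]-2,6-dimethoxyphenol, via tetrakis(formate) 12 (not isolated)
Conditions: mCPBA (6 equiv), CH2Cl2, 0 °C → rt; reductive aqueous wash; then K2CO3 (cat.), MeOH, Ar, 0 °C; dilute HCl
Reagents that add atoms: 3-chloroperbenzoic acid (mCPBA), O=C(OO)c1cccc(Cl)c1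
Why: This is a fourfold Baeyer–Villiger oxidation of aryl aldehydes, and the closest known reaction is the peracid (Dakin-type) conversion of alkoxybenzaldehydes into phenols. Each formyl carbonyl adds the peracid to give a Criegee adduct, and the aryl group then shifts from carbon to the nearer peroxide oxygen as 3-chlorobenzoate leaves, giving an aryl formate and one new aryl C–O bond per site, four in all. No ring is closed and no stereocentre is formed. The first selectivity needed is aryl over hydride migration at every site: on rings C, D and E the migrating carbon has two ortho oxygens and a para aryloxy oxygen, and on ring A a para aryloxy oxygen, whose lone pairs stabilise the electron-poor migrating carbon so that aryl migration should dominate. The second is oxidation of the carbonyl groups in preference to the rings; the formyl and then formyloxy groups keep four of the five rings comparatively electron-poor, and the products stay masked as the formates of 12 until the peracid has been destroyed. Catalytic K2CO3 in methanol under argon then transfers the four formyl groups to methanol and frees the phenols of 13.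

Step 10
Reactants: 13 4-[4-(4-hydroxy-2,6-dimethoxyphenoxy)-2,6-dimethoxyphenoxy]-3-[4-hydroxy-3-(4-hydroxy-3,5-dimethoxyphenoxy)-5-methoxyphenoxy]-2,6-dimethoxyphenol
Product: 14 5-[4-(2,4,6-trihydroxyphenoxy)-2,6-dihydroxyphenoxy]-4-[3,4-dihydroxy-5-(3,4,5-trihydroxyphenoxy)phenoxy]benzene-1,2,3-triol
Conditions: BBr3 (excess), CH2Cl2, −78 °C → rt; H2O, 0 °C; isolation under Ar
Reagents that add atoms: none
Why: Lewis acid cleavage of aryl methyl ethers: BBr3 coordinates each methoxy oxygen and bromide removes the methyl group by SN2 attack; the diaryl ether bonds offer no sp3 carbon and should survive, and the acidic medium protects the polyphenol from autoxidation.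

## Compound list

1 | 4-fluoro-2,6-dimethoxybenzaldehyde | COc1cc(F)cc(OC)c1C=O | starting material
2 | 4-fluoro-2-hydroxy-6-methoxybenzaldehyde | COc1cc(F)cc(O)c1C=O | intermediate
3 | 4-fluoro-2-(4-formyl-3,5-dimethoxyphenoxy)-6-methoxybenzaldehyde | COc1cc(F)cc(Oc2cc(OC)c(C=O)c(OC)c2)c1C=O | intermediate
4 | 3-bromo-4-fluoro-2,6-dimethoxybenzaldehyde | COc1cc(F)c(Br)c(OC)c1C=O | intermediate
5 | 4-fluoro-2,6-dimethoxy-3-(4,4,5,5-tetramethyl-1,3,2-dioxaborolan-2-yl)benzaldehyde | COc1cc(F)c(B2OC(C)(C)C(C)(C)O2)c(OC)c1C=O | intermediate
6 | 4-fluoro-3-hydroxy-2,6-dimethoxybenzaldehyde | COc1cc(F)c(O)c(OC)c1C=O | intermediate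
7 | 4-fluoro-3-[4-formyl-3-(4-formyl-3,5-dimethoxyphenoxy)-5-methoxyphenoxy]-2,6-dimethoxybenzaldehyde | COc1cc(F)c(Oc2cc(OC)c(C=O)c(Oc3cc(OC)c(C=O)c(OC)c3)c2)c(OC)c1C=O | intermediate
8 | 2,6-dimethoxybenzene-1,4-diol | COc1cc(O)cc(OC)c1O | starting material
9 | 4-fluoro-3,5-dimethoxybenzaldehyde | COc1cc(C=O)cc(OC)c1F | starting material
10 | 4-(4-hydroxy-3,5-dimethoxyphenoxy)-3,5-dimethoxybenzaldehyde | COc1cc(C=O)cc(OC)c1Oc1cc(OC)c(O)c(OC)c1 | intermediate
11 | 4-[4-(4-formyl-2,6-dimethoxyphenoxy)-2,6-dimethoxyphenoxy]-3-[4-formyl-3-(4-formyl-3,5-dimethoxyphenoxy)-5-methoxyphenoxy]-2,6-dimethoxybenzaldehyde | O=Cc1cc(OC)c(Oc2cc(OC)c(Oc3cc(OC)c(C=O)c(OC)c3Oc3cc(OC)c(C=O)c(Oc4cc(OC)c(C=O)c(OC)c4)c3)c(OC)c2)c(OC)c1 | intermediate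
12 | tetrakis(formate) of 13: 4-[4-(4-formyloxy-2,6-dimethoxyphenoxy)-2,6-dimethoxyphenoxy]-3-[4-formyloxy-3-(4-formyloxy-3,5-dimethoxyphenoxy)-5-methoxyphenoxy]-2,6-dimethoxyphenyl formate | O=COc1cc(OC)c(Oc2cc(OC)c(Oc3cc(OC)c(OC=O)c(OC)c3Oc3cc(OC)c(OC=O)c(Oc4cc(OC)c(OC=O)c(OC)c4)c3)c(OC)c2)c(OC)c1 | intermediate
13 | 4-[4-(4-hydroxy-2,6-dimethoxyphenoxy)-2,6-dimethoxyphenoxy]-3-[4-hydroxy-3-(4-hydroxy-3,5-dimethoxyphenoxy)-5-methoxyphenoxy]-2,6-dimethoxyphenol | Oc1cc(OC)c(Oc2cc(OC)c(Oc3cc(OC)c(O)c(OC)c3Oc3cc(OC)c(O)c(Oc4cc(OC)c(O)c(OC)c4)c3)c(OC)c2)c(OC)c1 | intermediate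
14 | 5-[4-(2,4,6-trihydroxyphenoxy)-2,6-dihydroxyphenoxy]-4-[3,4-dihydroxy-5-(3,4,5-trihydroxyphenoxy)phenoxy]benzene-1,2,3-triol | Oc1cc(O)c(Oc2cc(O)c(Oc3cc(O)c(O)c(O)c3Oc3cc(O)c(O)c(Oc4cc(O)c(O)c(O)c4)c3)c(O)c2)c(O)c1 | target

## Step count and least certain steps

Total: 10 steps from 1, 8 and 9. Longest linear sequence: 7 steps (steps 3, 4, 5, 6, 8, 9, 10).

**Step 9 (key step).**
- Risk: the migration selectivity may be uneven. The ring A formyl group has no ortho oxygen, so hydride migration there could divert part of the material to a carboxylic acid. Driving that slower site with more peracid invites electrophilic hydroxylation of ring B, the one ring without a deactivating group.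
- Fallback (sets out from 11, returns at 13): the formyl groups are first changed into acetyl groups, so that the only competitor of aryl migration is a methyl group and no acid can form. MeMgBr in THF at 0 °C should add to all four aldehydes of 11 and give the tetrakis(1-hydroxyethyl) compound F1 as a mixture of diastereomers, which is of no consequence. Dess–Martin periodinane with NaHCO3 in CH2Cl2 oxidises it to the tetrakis(methyl ketone) F2. mCPBA with a catalytic amount of trifluoroacetic acid in CH2Cl2 converts F2 into the tetraacetate F3 by Baeyer–Villiger oxidation. Catalytic K2CO3 in methanol under argon removes the acetyl groups and gives 13.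

**Step 8.**
- Risk: addition of a 2,6-disubstituted phenoxide to a fluorine-bearing carbon with an ortho aryloxy group may be slow. Displacement of aryloxy groups at the unhindered carbons para to the ring D and ring E formyl groups could then compete and scramble the chain. Neither partner can be used in large excess cheaply.
- Fallback (sets out from 6, uses 10 and 3, returns at 11): the crowded ether is made first on a small electrophile with a single reactive site. MOMCl and iPr2NEt in CH2Cl2 convert 6 into 4-fluoro-2,6-dimethoxy-3-(methoxymethoxy)benzaldehyde F4. Its fluoride is displaced by 10 (Cs2CO3, DMSO, 100 °C, F4 in excess) to give 4-[4-(4-formyl-2,6-dimethoxyphenoxy)-2,6-dimethoxyphenoxy]-2,6-dimethoxy-3-(methoxymethoxy)benzaldehyde F5. Aqueous HCl in THF frees the ring C phenol, 4-[4-(4-formyl-2,6-dimethoxyphenoxy)-2,6-dimethoxyphenoxy]-3-hydroxy-2,6-dimethoxybenzaldehyde F6. F6 and the unhindered fluoride of 3 (K2CO3, DMF, 70 °C) then give 11.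

**Step 2.**
- Risk: chain growth. The fluoride of product 3 is about as reactive as that of 1, so the phenoxide of 2 may arylate 3 as well, and only the excess of 1 holds this back.
- Fallback (sets out from 2, returns at 3): the formyl group of 2 is masked so that its fluoride has no activating group at any stage. Ethane-1,2-diol with catalytic TsOH in toluene under water removal gives 2-(1,3-dioxolan-2-yl)-5-fluoro-3-methoxyphenol F7. Its phenoxide, now also a better nucleophile, reacts with 1 (1.1 equiv, K2CO3, DMF, 90 °C) to give 4-[2-(1,3-dioxolan-2-yl)-5-fluoro-3-methoxyphenoxy]-2,6-dimethoxybenzaldehyde F8. Dilute HCl in THF/water removes the acetal and gives 3.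

**Step 4.**
- Risk: oxidative addition at the bromide between fluorine and methoxy may be slow, leading to loss of bromine by reduction. The boronate, which has two ortho heteroatoms, may lose boron by protonolysis.
- Fallback (sets out from 1, returns at 6): the oxygen is introduced by directed metalation without palladium. Trimethyl orthoformate with catalytic TsOH in methanol converts 1 into its dimethyl acetal, 2-(dimethoxymethyl)-5-fluoro-1,3-dimethoxybenzene F9. n-BuLi in THF at −78 °C deprotonates the ring CH between fluorine and methoxy, the only kind present. B(OMe)3 followed by H2O2 turns the carbanion into 3-(dimethoxymethyl)-6-fluoro-2,4-dimethoxyphenol F10. Dilute aqueous HCl cleaves the acetal and gives 6.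

**Step 10.**
- Risk: ether cleavage may be incomplete at the crowded methoxy groups, and the thirteen-fold phenol may oxidise in air during aqueous work-up and chromatography.
- Fallback (sets out from 13, returns at 14): after the same BBr3 treatment, crude 14 is not purified but acetylated at once (Ac2O, pyridine) to the tridecaacetate F11. F11 is stable, can be purified on silica and can be checked for complete demethylation. HCl in methanol at rt then removes the acetyl groups under acidic, non-oxidising conditions and gives 14.

## Further compounds

F1 | step 9 | tetrakis(1-hydroxyethyl) analogue of 11 (each CHO replaced by CH(OH)CH3), mixture of diastereomers | CC(O)c1cc(OC)c(Oc2cc(OC)c(Oc3cc(OC)c(C(C)O)c(OC)c3Oc3cc(OC)c(C(C)O)c(Oc4cc(OC)c(C(C)O)c(OC)c4)c3)c(OC)c2)c(OC)c1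
F2 | step 9 | tetrakis(methyl ketone) analogue of 11 (each CHO replaced by COCH3) | CC(=O)c1cc(OC)c(Oc2cc(OC)c(Oc3cc(OC)c(C(C)=O)c(OC)c3Oc3cc(OC)c(C(C)=O)c(Oc4cc(OC)c(C(C)=O)c(OC)c4)c3)c(OC)c2)c(OC)c1
F3 | step 9 | tetraacetate of 13 | CC(=O)Oc1cc(OC)c(Oc2cc(OC)c(Oc3cc(OC)c(OC(C)=O)c(OC)c3Oc3cc(OC)c(OC(C)=O)c(Oc4cc(OC)c(OC(C)=O)c(OC)c4)c3)c(OC)c2)c(OC)c1
F4 | step 8 | 4-fluoro-2,6-dimethoxy-3-(methoxymethoxy)benzaldehyde | COCOc1c(F)cc(OC)c(C=O)c1OC
F5 | step 8 | 4-[4-(4-formyl-2,6-dimethoxyphenoxy)-2,6-dimethoxyphenoxy]-2,6-dimethoxy-3-(methoxymethoxy)benzaldehyde | COCOc1c(Oc2c(OC)cc(Oc3c(OC)cc(C=O)cc3OC)cc2OC)cc(OC)c(C=O)c1OC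
F6 | step 8 | 4-[4-(4-formyl-2,6-dimethoxyphenoxy)-2,6-dimethoxyphenoxy]-3-hydroxy-2,6-dimethoxybenzaldehyde | Oc1c(Oc2c(OC)cc(Oc3c(OC)cc(C=O)cc3OC)cc2OC)cc(OC)c(C=O)c1OC
F7 | step 2 | 2-(1,3-dioxolan-2-yl)-5-fluoro-3-methoxyphenol | COc1cc(F)cc(O)c1C1OCCO1
F8 | step 2 | 4-[2-(1,3-dioxolan-2-yl)-5-fluoro-3-methoxyphenoxy]-2,6-dimethoxybenzaldehyde | COc1cc(F)cc(Oc2cc(OC)c(C=O)c(OC)c2)c1C1OCCO1
F9 | step 4 | 2-(dimethoxymethyl)-5-fluoro-1,3-dimethoxybenzene | COc1cc(F)cc(OC)c1C(OC)OC
F10 | step 4 | 3-(dimethoxymethyl)-6-fluoro-2,4-dimethoxyphenol | COc1cc(F)c(O)c(OC)c1C(OC)OC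
F11 | step 10 | tridecaacetate of 14 | CC(=O)Oc1cc(OC(C)=O)c(Oc2cc(OC(C)=O)c(Oc3cc(OC(C)=O)c(OC(C)=O)c(OC(C)=O)c3Oc3cc(OC(C)=O)c(OC(C)=O)c(Oc4cc(OC(C)=O)c(OC(C)=O)c(OC(C)=O)c4)c3)c(OC(C)=O)c2)c(OC(C)=O)c1
A1 | alternative 1 | dodecamethyl ether of 14 with the ring C hydroxyl next to the ring C hydrogen free | COc1cc(OC)c(Oc2cc(OC)c(Oc3cc(O)c(OC)c(OC)c3Oc3cc(OC)c(OC)c(Oc4cc(OC)c(OC)c(OC)c4)c3)c(OC)c2)c(OC)c1
A2 | alternative 1 | 2-[3,4-dimethoxy-5-(3,4,5-trimethoxyphenoxy)phenoxy]-3,4-dimethoxycyclobut-2-en-1-one | O=C1C(Oc2cc(OC)c(OC)c(Oc3cc(OC)c(OC)c(OC)c3)c2)=C(OC)C1OC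
A3 | alternative 1 | 2-(ethynyloxy)-1,3-dimethoxy-5-(2,4,6-trimethoxyphenoxy)benzene | C#COc1c(OC)cc(Oc2c(OC)cc(OC)cc2OC)cc1OC
A4 | alternative 2 | dimethyl 2,4,6-trihydroxy-5-{3,5-dimethoxy-4-[3,4,5-trimethoxy-2-(3,4-dimethoxy-5-(3,4,5-trimethoxyphenoxy)phenoxy)phenoxy]phenoxy}benzene-1,3-dicarboxylate | COC(=O)c1c(O)c(C(=O)OC)c(O)c(Oc2cc(OC)c(Oc3cc(OC)c(OC)c(OC)c3Oc3cc(OC)c(OC)c(Oc4cc(OC)c(OC)c(OC)c4)c3)c(OC)c2)c1O
A5 | alternative 2 | dimethyl 2-{3,5-dimethoxy-4-[3,4,5-trimethoxy-2-(3,4-dimethoxy-5-(3,4,5-trimethoxyphenoxy)phenoxy)phenoxy]phenoxy}propanedioate | COC(=O)C(Oc1cc(OC)c(Oc2cc(OC)c(OC)c(OC)c2Oc2cc(OC)c(OC)c(Oc3cc(OC)c(OC)c(OC)c3)c2)c(OC)c1)C(=O)OC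
A6 | alternative 2 | dimethyl 3-oxopentanedioate | COC(=O)CC(=O)CC(=O)OC
A7 | alternative 3 | tridecamethyl ether of 14 | COc1cc(OC)c(Oc2cc(OC)c(Oc3cc(OC)c(OC)c(OC)c3Oc3cc(OC)c(OC)c(Oc4cc(OC)c(OC)c(OC)c4)c3)c(OC)c2)c(OC)c1
A8 | alternative 3 | 2,3,4-trimethoxy-6-[2,6-dimethoxy-4-(2,4,6-trimethoxyphenoxy)phenoxy]phenyl 3,4-dimethoxy-5-[(3,4,5-trimethoxybenzoyl)oxy]benzoate | COc1cc(OC)c(Oc2cc(OC)c(Oc3cc(OC)c(OC)c(OC)c3OC(=O)c3cc(OC)c(OC)c(OC(=O)c4cc(OC)c(OC)c(OC)c4)c3)c(OC)c2)c(OC)c1
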